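The product in both earlier runs leads left-handed early and ends nearly even, with substrate still standing. The quick number asked for can be read from that drift, and the hunch of a tie can be tested with it.

| flask | left-handed substrate | right-handed substrate | gas | free catalyst | remark | time |
|---|---|---|---|---|---|---|
| Monday's | 0.30 M | 0.30 M | 88 mM (held) | 4.7 mM | run made earlier |  |
| Saturday's | 0.30 M | 0.30 M | 88 mM (held) | 11 mM | run made earlier |  |
| north-east | 0.30 M | 0.30 M | 88 mM (held) | 7.5 mM |  | 25 min |
| south-west | 0.30 M | 0.30 M | 88 mM (held) | 4.0 mM |  | 25 min |

- Monday's (time / min: left-handed product / %, right-handed product / %): 2.00: 6.1, 3.0; 3.00: 7.0, 4.9; 5.00: 9.4, 7.2; 8.00: 9.9, 8.4; 10.0: 10.1, 9.6; 15.0: 12.5, 10.8; 25.0: 13.4, 13.1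
- Saturday's (time / min: left-handed product / %, right-handed product / %): 2.00: 10.9, 5.8; 3.00: 10.6, 7.8; 5.00: 12.1, 9.6; 8.00: 12.6, 11.3; 10.0: 14.4, 12.6; 15.0: 14.4, 14.5; 25.0: 15.8, 15.5

(readings scatter by 0.5 percentage points)

- which one finishes higher in excess of left-handed product over right-handed product in the product ("neither" within 2 percentage points) (north-east / south-west / neither)
- excess of left-handed product over right-handed product in the product at the end, north-east
- excess of left-handed product over right-handed product in the product at the end, south-west

- free catalyst is single-handed; left-handed substrate and right-handed substrate are mirror images of each other, charged as a racemate, each of them at the stated concentration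
- at the start none of partner is dissolved
- the earlier runs were read with a standard deviation of 0.5 percentage points
- what may be going on: free catalyst + left-handed substrate <-> catalyst intermediate A; free catalyst + right-handed substrate <-> catalyst intermediate B; partner + catalyst intermediate A -> free catalyst + left-handed product; partner + catalyst intermediate B -> free catalyst + right-handed product; left-handed product <-> right-handed product; 2 free catalyst -> spent catalyst; gas <-> partner
- an excess is the difference of the two amounts in percent of their sum
- an excess is below zero if the other one leads

The left-handed product and right-handed product are taken to interconvert (racemisation). The catalyst then feeds the gap between them while the interconversion drains it. Taking the two rates as balanced, the gap follows the output. Pooled around 5.00 min, the two runs read 1.72 min. This is the lag: the gap between the products divided by the rate at which their sum grows.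

The excess at a moment is then the lag times the fractional growth of the sum. The comparison drifts as output fades. Over the last interval, this reckoning gives 2.08% for Monday's run and 1.32% for Saturday's. South-west's free catalyst of 4.0 mM lies below Monday's 4.7 mM, and north-east's 7.5 mM lies between Monday's and Saturday's 11 mM. The spread of 0.76 percentage points between the two runs is smaller than the margin, so the call is a tie.

The forecast also says neither, with 1.2% (0.2% to 3%) for north-east and 1.7% (0.4% to 4%) for south-west; by its reasoning, late output “sustains a steady gap”. The figure here for Monday's run is higher than the forecast's for south-west.

The flasks give neither: 0.679% for north-east and 0.903% for south-west.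

    free catalyst + left-handed substrate ⇌ catalyst intermediate A (K = 3.50 L mol⁻¹, k = 4.48 L mol⁻¹ s⁻¹)
    free catalyst + right-handed substrate ⇌ catalyst intermediate B (K = 1.34 L mol⁻¹, k = 4.19 L mol⁻¹ s⁻¹)
    partner + catalyst intermediate A → free catalyst + left-handed product (k = 4.38 L mol⁻¹ s⁻¹)
    partner + catalyst intermediate B → free catalyst + right-handed product (k = 2.10 L mol⁻¹ s⁻¹)
    left-handed product ⇌ right-handed product (k = 0.00513 s⁻¹)
    2 free catalyst → spent catalyst (k = 5.92 L mol⁻¹ s⁻¹)
    gas ⇌ partner, rate k7*(csat - [partner]) (kL = 0.623 s⁻¹)

At 25.0 min, the intermediates and constants make the product sum in north-east grow at 0.00819 min⁻¹. The lag turns that into 1.41%, against 0.679% in the flask. The same flask stopped at 6.0 min grows at 0.0594 min⁻¹. There the lag gives 10.2%, and the flask stands at 8.10%.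

The readings are calculated with constants of no real substance, noise included.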